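Read at 5.0 h, the flask stands well past the lag in the runs. Your hunch goes below as the forecast; first, the case:

| setting | elm | alder | cedar | flask |
|---|---|---|---|---|
| starting material | 0.28 M | 1.1 M | 0.57 M | 0.57 M |
| reagent in the second phase | 2 equiv | 2 equiv | 4 equiv | 2.00 equiv |
| remark | run made earlier | run made earlier | run made earlier |  |
| time |  |  |  | 5.0 h |
| volume of the second phase over the first |  |  |  | 2.0 |

- elm (time / h: target / %): 0.417: 0; 1.00: 1; 2.00: 5; 3.00: 5
- alder (time / h: target / %): 0.417: 1; 1.00: 4; 2.00: 10; 3.00: 17
- cedar (time / h: target / %): 0.417: 1; 1.00: 4; 2.00: 12; 3.00: 17

(standard deviation of a reading: 1.5 percentage points)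

- in the second phase: reagent in the second phase; everything else is in the first
- charges count per volume of the first phase; a concentration in a rate is the amount of a species over the volume of its own phase; every rate counts per litre of the first phase
- reactions considered so far: reagent in the reaction phase + target -> over-reacted product; starting material + reagent in the reaction phase -> target; reagent in the reaction phase + target -> over-reaction product; reagent in the reaction phase <-> reagent in the second phase
- the earlier runs hold the two phases in the same ratio of volumes as the flask asked about

- winter: doubling the transfer coefficient of the reagent in the second phase, all else as stated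
- dusk: doubling the amount of reagent in the second phase, all else as stated

* amount of target at 5.0 h, in percent of the starting material charged
* the change that raises the amount of target at 5.0 h, in percent of the starting material charged most ("none" if none brings more than 2 percentage points) (winter / dusk / none)
* amount of target at 5.0 h, in percent of the starting material charged, after dusk

My reckoning: follow the fraction of starting material left, not the target made. Take the clearing rate, the hourly fall in the logarithm of that fraction (a pseudo-first-order constant), scaled to the reagent charged per litre of the first phase. Read cedar from 1.00 h to 3.00 h and scale to the flask's half loading: 0.0364 h⁻¹. Scale cedar's early loss the same way, run this rate on to 5.0 h, and 84.7 % stays. Counted as target, that loss gives 15.3 %, above the forecast. If dusk doubles the rate, square the fraction: 71.7 % left.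

The forecast says 13.5 % (11 % to 16 %), dusk as the best change, and 25 % after it (20 % to 30 %), holding that “Doubling transfer only shortens the lag”.

    reagent in the reaction phase + target → over-reacted product (k = 7.54 × 10⁻⁴ L mol⁻¹ min⁻¹)
    starting material + reagent in the reaction phase → target (k = 0.00215 L mol⁻¹ min⁻¹)
    reagent in the reaction phase + target → over-reaction product (k = 0.00315 L mol⁻¹ min⁻¹)
    reagent in the reaction phase ⇌ reagent in the second phase, rate k4*([reagent in the reaction phase] - [reagent in the second phase]/K4) per volume of the first phase (partition coefficient = 0.380, kL = 0.00509 min⁻¹)

The flask gives 18.5 %, and dusk 25.4 %. Dusk's pick would fall if winter's gain of 2 percentage points outran dusk's 6.9 points; it does not. The flask holds 76 % of its starting material, and from 3.0 h to 5.0 h clears at 0.0665 h⁻¹, faster than my rate. Reagent in the second phase drains to 40.7 % of its charge; kept from running short, the flask's target stands at 23.5 %, not 18.5 %, and over-reaction product takes a further 4.15 %. Read at 3.0 h, my rate leaves 91.1 %; that flask holds 87 %.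

(The data come from a simulation on assumed constants; scatter was added.)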